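All runs were computed for an exercise; noise was put on by code.

* part of the left-handed substrate and right-handed substrate together gone at 5.0 min
* the left-handed product standing at 5.0 min, as a percentage of the left-handed substrate and right-handed substrate together charged

| setting | autumn | dawn | spring | flask |
|---|---|---|---|---|
| left-handed substrate | 0.010 M | 0.010 M | 0.010 M | 0.010 M |
| right-handed substrate | 0.010 M | 0.010 M | 0.010 M | 0.010 M |
| partner | 3 equiv | 3 equiv | 1.5 equiv | 3.00 equiv |
| free catalyst | 0.067 mol% | 0.15 mol% | 0.1 mol% | 0.1 mol% |
| remark | run made earlier | run made earlier | run made earlier |  |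
| time |  |  |  | 5.0 min |

| run | time / min | left-handed substrate / % | left-handed product / % |
|---|---|---|---|
| autumn | 0.833 | 28.4 | 22.0 |
| autumn | 1.50 | 26.3 | 23.2 |
| autumn | 2.50 | 25.8 | 23.2 |
| autumn | 3.00 | 26.3 | 23.8 |
| autumn | 4.00 | 27.0 | 23.5 |
| autumn | 5.00 | 26.5 | 24.1 |
| autumn | 6.00 | 25.9 | 24.0 |
| dawn | 0.333 | 22.2 | 28.0 |
| dawn | 1.00 | 14.3 | 35.5 |
| dawn | 1.50 | 13.7 | 36.3 |
| dawn | 2.50 | 13.4 | 36.2 |
| dawn | 4.00 | 12.9 | 36.2 |
| dawn | 5.00 | 13.3 | 36.7 |
| dawn | 6.00 | 14.2 | 36.5 |
| spring | 0.500 | 35.1 | 14.6 |
| spring | 1.50 | 32.5 | 17.1 |
| spring | 3.00 | 32.7 | 17.3 |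
| spring | 4.00 | 32.6 | 17.4 |
| spring | 6.00 | 32.8 | 17.3 |

(each reading ± 0.3 percentage points)

1. The reading at 5.0 min comes later than the 1.50 min from which autumn, dawn and spring stand flat within the scatter of 0.3 percentage points, so we need the plateau, not a rate.

2. We call the stopping number N the natural log of the left-handed half of the charge over plateau c(left-handed substrate). Plateau means give 26.3% in autumn, 13.5% in dawn and 32.6% in spring, so N reads 0.642, 1.31 and 0.426.

3. Way one keeps the flask's partner: on the straight line through autumn and dawn, the flask's stopping number N is 0.908.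

4. Way two starts from spring, which has the flask's loading and half its partner. Scaling N in proportion to partner gives 0.852.

5. These leave left-handed substrate at 20.2% and 21.3%, a gap of 1.1 points, wider than the scatter. Way one stays inside the runs: at 3.00 equiv of partner, the flask's 0.1 mol% of free catalyst lies between autumn's 0.067 mol% and dawn's 0.15 mol%. Way two assumes N in proportion to partner, and with spring as its one run at that loading we cannot test this, so we judge that way two is the one that cheats. We keep way one.

6. Left-handed substrate and product sum to about the left-handed half, so we expect left-handed product at 29.8%. The runs list no right-handed reading, so conversion is that plus a share we cannot reckon.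

7. The forecast gave conversion 30% and left-handed product 29.8%, saying “I assume it is essentially untouched”.

    free catalyst + left-handed substrate ⇌ catalyst intermediate A (K = 77.0 M⁻¹, k = 42000 M⁻¹ s⁻¹)
    free catalyst + right-handed substrate ⇌ catalyst intermediate B (K = 51.0 M⁻¹, k = 1.00 × 10⁵ M⁻¹ s⁻¹)
    partner + catalyst intermediate A → free catalyst + left-handed product (k = 4600 M⁻¹ s⁻¹)
    partner + catalyst intermediate B → free catalyst + right-handed product (k = 2100 M⁻¹ s⁻¹)
    partner → decomposed reagent (k = 0.0390 s⁻¹)
    partner → decomposition product (k = 2.10 × 10⁻⁴ s⁻¹)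

The flask gives left-handed product 30.0% and conversion 43.2%. At 5.00 min, right-handed product at 13.1% stands beside left-handed product at 30.0%, and together they make up that conversion. Extending the autumn–dawn line to the neighbour flask with 0.17 mol% of free catalyst gives N = 1.47, hence left-handed substrate 11.5%. That neighbour flask holds 11.7%.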